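A direct plan would join C7 and C8 by a boron-mediated syn aldol reaction of the N-(aryloxyacetyl)oxazolidinone A1, built from eugenol, with 3,4,5-trimethoxybenzaldehyde to give adduct A2.
Its weakest part would be the lowering of C9 from the imide to a methyl group: silylation of C7–OH, reductive loss of the auxiliary, sulfonylation to A3, hydride displacement and a last desilylation would be five operations that add no skeletal bond, and the displacement beside two oxygen-bearing stereocentres could turn into elimination.
The run-up would cost as much: four steps and a stoichiometric auxiliary to make A1 for a single C–C bond.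
The hydroboration–oxidation of the allyl group of A4 would fall on the second-to-last compound, the step one would least like to run on material that carries all the stereochemical work.

**Plan of the new route**
The retrosynthesis cuts C7–H first (alcohol 8 back to the racemic ketone 7), then the C8–O bond to ring B (bromoketone 5 + phenol 6), then C8–Br, then the ethyl group from nitrile 1. Both benzene rings are bought and no ring is formed.
The feature used is C8–H: it lies between the C7 carbonyl conjugated to ring A and the aryloxy oxygen of ring B, so C8 racemises at the ketone stage. One chiral hydrogenation catalyst should therefore set C7 and C8 together by dynamic kinetic resolution.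
C9 is a methyl group from the first step, no auxiliary or protecting group is used, and the hydroxypropyl chain comes with phenol 6, so nothing is deoxygenated or hydroborated late.

Key step: step 4

Remark: 4-(3-hydroxypropyl)-2-methoxyphenol (dihydroconiferyl alcohol, 6) is taken as a purchased compound.
Abbreviations: xylBINAP = 2,2'-bis[di(3,5-dimethylphenyl)phosphino]-1,1'-binaphthyl; DAIPEN = 1,1-bis(4-methoxyphenyl)-3-methylbutane-1,2-diamine.

Step 1
Reactants: 1 3,4,5-trimethoxybenzonitrile; 2 ethylmagnesium bromide
Product: 4 1-(3,4,5-trimethoxyphenyl)propan-1-one, via N-bromomagnesio ketimine 3 (not isolated)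
Conditions: EtMgBr (1.5 equiv, 3 M in Et2O), toluene, 80 °C, 4 h; then 2 M HCl, rt, 2 h
Reagents that add atoms: water, O (gives the carbonyl oxygen)
Why: Grignard addition to a nitrile: the ethyl carbanion adds once to C7 to give the N-magnesio ketimine 3, which is inert to a second addition and is hydrolysed by aqueous acid to the ketone, so C9 is a methyl group from the outset and ring A keeps its 3,4,5-pattern, which a Friedel–Crafts acylation of 1,2,3-trimethoxybenzene would not give.

Step 2
Reactants: 4 1-(3,4,5-trimethoxyphenyl)propan-1-one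
Product: 5 2-bromo-1-(3,4,5-trimethoxyphenyl)propan-1-one (racemic)
Conditions: CuBr2 (2.1 equiv), EtOAc/CHCl3 1:1, reflux, 4 h
Reagents that add atoms: copper dibromide, Br[Cu]Br
Why: Ketone α-bromination with CuBr2 proceeds through the enol and transfers bromine only to the enolisable C8 position, with no free bromine to attack the electron-rich ring A; the new C8 centre is racemic and is meant to be.

Step 3
Reactants: 5 2-bromo-1-(3,4,5-trimethoxyphenyl)propan-1-one; 6 4-(3-hydroxypropyl)-2-methoxyphenol
Product: 7 2-[4-(3-hydroxypropyl)-2-methoxyphenoxy]-1-(3,4,5-trimethoxyphenyl)propan-1-one (racemic)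
Conditions: 6 (1.05 equiv), K2CO3 (2 equiv), acetone, reflux, 8 h
Reagents that add atoms: none
Why: Williamson ether synthesis: the potassium phenoxide of 6 displaces the bromide activated by the neighbouring carbonyl in an SN2 reaction, whereas the primary alcohol (pKa about 16) is not deprotonated by carbonate and stays free, and the racemic C8 centre is left for the next step to resolve.

Step 4
Reactants: 7 2-[4-(3-hydroxypropyl)-2-methoxyphenoxy]-1-(3,4,5-trimethoxyphenyl)propan-1-one (racemic)
Product: 8 surinamensinol A, (1R,2R)-2-[4-(3-hydroxypropyl)-2-methoxyphenoxy]-1-(3,4,5-trimethoxyphenyl)propan-1-ol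
Conditions: trans-RuCl2[(R)-xylBINAP][(R)-DAIPEN] (0.5 mol %), KOtBu (10 mol %), H2 (10 atm), i-PrOH, 25 °C, 16 h
Reagents that add atoms: none
Why: The 18-electron hydride RuH2(diphosphine)(diamine) should pass Ru–H and N–H to the C7 carbonyl in an outer-sphere six-centre transition state while KOtBu interconverts the two enantiomers of 7 through the C8 potassium enolate, so that the whole racemate drains through the faster-reacting enantiomer. The closest known reaction type is the asymmetric hydrogenation of racemic α-heteroatom-substituted ketones with dynamic kinetic resolution by bifunctional ruthenium diphosphine–diamine catalysts (Noyori hydrogenation of α-amido propiophenones and 2-alkoxycycloalkanones); no ring is closed. C7 is set by the catalyst: the (R)-diphosphine/(R)-diamine pair is the antipode that reduces acetophenone to (S)-1-phenylethanol, and with ring A in the place of phenyl and C8 in that of methyl the same facial delivery is (7R), because C8 outranks ring A. C8 is set by selection between the enantiomers: the coordinatively saturated hydride cannot chelate the ether oxygens, so the Felkin–Anh geometry with the C8–O(ring B) bond anti to the incoming hydride and C8–H on the ring A side should rule, and for (7R) delivery this geometry is open only to the (8R)-ketone, which gives the syn (threo) 7R,8R product. The step needs racemisation of C8 to outrun reduction of the (8S)-ketone, and this is secured by C8–H lying between the aroyl carbonyl and the aryloxy oxygen. Once C7 is reduced C8–H is no longer acidic, so the product should not epimerise under the base.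

## Compound list
1 | 3,4,5-trimethoxybenzonitrile | COc1cc(C#N)cc(OC)c1OC | starting material
2 | ethylmagnesium bromide | CC[Mg]Br | starting material
3 | N-bromomagnesio ketimine of 4 | CCC(=N[Mg]Br)c1cc(OC)c(OC)c(OC)c1 | intermediate (not isolated)
4 | 1-(3,4,5-trimethoxyphenyl)propan-1-one | CCC(=O)c1cc(OC)c(OC)c(OC)c1 | intermediate
5 | 2-bromo-1-(3,4,5-trimethoxyphenyl)propan-1-one (racemic) | CC(Br)C(=O)c1cc(OC)c(OC)c(OC)c1 | intermediate
6 | 4-(3-hydroxypropyl)-2-methoxyphenol (dihydroconiferyl alcohol) | COc1cc(CCCO)ccc1O | starting material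
7 | 2-[4-(3-hydroxypropyl)-2-methoxyphenoxy]-1-(3,4,5-trimethoxyphenyl)propan-1-one (racemic) | COc1cc(CCCO)ccc1OC(C)C(=O)c1cc(OC)c(OC)c(OC)c1 | intermediate
8 | surinamensinol A, (1R,2R)-2-[4-(3-hydroxypropyl)-2-methoxyphenoxy]-1-(3,4,5-trimethoxyphenyl)propan-1-ol (7R,8R) | COc1cc(CCCO)ccc1O[C@H](C)[C@H](O)c1cc(OC)c(OC)c(OC)c1 | target

Total step count: 4. Longest linear sequence: 4 steps (1 → 4 → 5 → 7 → 8).

**Steps most likely to fail**

Step 4. Racemisation of C8 may be slower than reduction of the mismatched (8S)-ketone, or the Felkin preference may be weak, so that the erythro isomer builds up. The fallback fixes C8 from the chiral pool and sets C7 by substrate control. It sets out from 6 and comes back at 8.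
- Alkylation of 6 with purchased ethyl (S)-2-(tosyloxy)propanoate (K2CO3, MeCN, 60 °C, SN2 with inversion) would give ethyl (R)-2-[4-(3-hydroxypropyl)-2-methoxyphenoxy]propanoate F1.
- MeNHOMe·HCl and i-PrMgCl (THF, −20 °C) would turn it into (R)-2-[4-(3-hydroxypropyl)-2-methoxyphenoxy]-N-methoxy-N-methylpropanamide F2.
- Purchased 3,4,5-trimethoxyphenylmagnesium bromide (2.5 equiv, THF, 0 °C; the first equivalent is spent on the hydroxyl group) would add once to give (R)-2-[4-(3-hydroxypropyl)-2-methoxyphenoxy]-1-(3,4,5-trimethoxyphenyl)propan-1-one F3.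
- Felkin-controlled reduction with the bulky, non-chelating LiB(s-Bu)3H (THF, −78 °C) would return to the route at 8.

Step 3. The enolisable secondary bromide may lose HBr, or displacement may be slow enough for by-products to build up. The fallback forms the C8–O bond on an α-bromo amide and makes the ketone afterwards by forming the C7–ring A bond. It sets out from 6 and comes back at 7.
- Alkylation of 6 with purchased racemic 2-bromo-N-methoxy-N-methylpropanamide (K2CO3, DMF, rt) would give racemic 2-[4-(3-hydroxypropyl)-2-methoxyphenoxy]-N-methoxy-N-methylpropanamide F4.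
- Purchased 3,4,5-trimethoxyphenylmagnesium bromide (2.5 equiv, THF, 0 °C) would add once to the amide and return to the route at 7.

Step 2. Bromine may enter the electron-rich ring A, or a second bromine may enter at C8. The fallback brings in the leaving group at C8 as oxygen, with no electrophilic halogen. It sets out from 4 and comes back at 7.
- TMSOTf and Et3N (CH2Cl2, 0 °C) would give (Z)-trimethyl{[1-(3,4,5-trimethoxyphenyl)prop-1-en-1-yl]oxy}silane F5.
- Rubottom oxidation (mCPBA, NaHCO3, CH2Cl2, −20 °C) would give 2-(trimethylsilyloxy)-1-(3,4,5-trimethoxyphenyl)propan-1-one F6, which dilute HCl in THF would cleave to racemic 2-hydroxy-1-(3,4,5-trimethoxyphenyl)propan-1-one F7.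
- MsCl and Et3N (CH2Cl2, 0 °C) would give racemic 1-oxo-1-(3,4,5-trimethoxyphenyl)propan-2-yl methanesulfonate F8.
- Phenol 6 and K2CO3 (acetone, reflux) would displace the mesylate and return to the route at 7.

## Further compounds
F1 | step 4 | ethyl (R)-2-[4-(3-hydroxypropyl)-2-methoxyphenoxy]propanoate | C[C@@H](Oc1ccc(CCCO)cc1OC)C(=O)OCC
F2 | step 4 | (R)-2-[4-(3-hydroxypropyl)-2-methoxyphenoxy]-N-methoxy-N-methylpropanamide | C[C@@H](Oc1ccc(CCCO)cc1OC)C(=O)N(C)OC
F3 | step 4 | (R)-2-[4-(3-hydroxypropyl)-2-methoxyphenoxy]-1-(3,4,5-trimethoxyphenyl)propan-1-one | C[C@@H](Oc1ccc(CCCO)cc1OC)C(=O)c1cc(OC)c(OC)c(OC)c1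
F4 | step 3 | 2-[4-(3-hydroxypropyl)-2-methoxyphenoxy]-N-methoxy-N-methylpropanamide (racemic) | CC(Oc1ccc(CCCO)cc1OC)C(=O)N(C)OC
F5 | step 2 | (Z)-trimethyl{[1-(3,4,5-trimethoxyphenyl)prop-1-en-1-yl]oxy}silane | C/C=C(\O[Si](C)(C)C)c1cc(OC)c(OC)c(OC)c1
F6 | step 2 | 2-(trimethylsilyloxy)-1-(3,4,5-trimethoxyphenyl)propan-1-one (racemic) | CC(O[Si](C)(C)C)C(=O)c1cc(OC)c(OC)c(OC)c1
F7 | step 2 | 2-hydroxy-1-(3,4,5-trimethoxyphenyl)propan-1-one (racemic) | CC(O)C(=O)c1cc(OC)c(OC)c(OC)c1
F8 | step 2 | 1-oxo-1-(3,4,5-trimethoxyphenyl)propan-2-yl methanesulfonate (racemic) | CC(OS(C)(=O)=O)C(=O)c1cc(OC)c(OC)c(OC)c1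
A1 | direct plan | (S)-3-[2-(4-allyl-2-methoxyphenoxy)acetyl]-4-benzyloxazolidin-2-one | COc1cc(CC=C)ccc1OCC(=O)N1C(=O)OC[C@@H]1Cc1ccccc1
A2 | direct plan | (S)-4-benzyl-3-[(2S,3R)-2-(4-allyl-2-methoxyphenoxy)-3-hydroxy-3-(3,4,5-trimethoxyphenyl)propanoyl]oxazolidin-2-one | COc1cc(CC=C)ccc1O[C@H](C(=O)N1C(=O)OC[C@@H]1Cc1ccccc1)[C@H](O)c1cc(OC)c(OC)c(OC)c1
A3 | direct plan | (2R,3R)-2-(4-allyl-2-methoxyphenoxy)-3-(tert-butyldimethylsilyloxy)-3-(3,4,5-trimethoxyphenyl)propyl 4-methylbenzenesulfonate | COc1cc(CC=C)ccc1O[C@H](COS(=O)(=O)c2ccc(C)cc2)[C@H](O[Si](C)(C)C(C)(C)C)c3cc(OC)c(OC)c(OC)c3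
A4 | direct plan | tert-butyl{[(1R,2R)-2-(4-allyl-2-methoxyphenoxy)-1-(3,4,5-trimethoxyphenyl)propyl]oxy}dimethylsilane | COc1cc(CC=C)ccc1O[C@H](C)[C@H](O[Si](C)(C)C(C)(C)C)c1cc(OC)c(OC)c(OC)c1
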